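## Retrosynthetic overview

- Numbering (alkaloid convention): pyrrolidine N4–C3–C2–C1–C9a; azepane N4–C5–C6–C7–C8–C9–C9a; tetrahydrofuran O–C8–C9–C10(Et)–C11; spiro-lactone C11–C12–C13(Me)–C14(=O)–O; side lactone C18–C19–C20(Me)–C21(=O)–O on C3.
- Late disconnections: C3–C18 (iridium-catalysed reductive vinylogous Mannich reaction on a C3 lactam, then hydrogenation sets C20) and the two C11–O bonds (acid-mediated decarboxylative spiroketalisation, C10 and C11 under thermodynamic control).
- Key disconnection C9–C10: a C10 carbanion held on the lactam nitrogen by a temporary acyl tether opens a cis-epoxide at C9, closing a temporary five-membered imide ring N4–C(=O)–C10–C9–C9a. The C8 alkoxide then takes the tether carbonyl (γ-lactone, tether ring cleaved), the freed N4 closes the azepane on a C5 chloride, and the tether carbon is later lost as CO2.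
- Enabling feature: N4 is bonded to C9a next to C9, the ring oxygen sits on C8 vicinal to C9, and C10 is α to the ketal carbon C11 (a masked ketone). C9 and C10 are therefore both natural donor positions (C8–O and C11–O are 1,4-related); the mismatch is resolved by making C9 an epoxide carbon and C10 a 1,3-dicarbonyl carbanion anchored to N4.
- Ring order: pyrrolidinone (chiral pool) → temporary imide ring (C9–C10) → γ-lactone → azepane → tetrahydrofuran and spiro-lactone together → side-chain lactone.

Key step: step 8

Remark: the centre between the two carbonyl groups (later C10) is carried as an epimer mixture from 10 to 18 and is drawn without configuration; deprotonated forms (enolates, alkoxides, amide anions) are counted as the numbered neutral compounds.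

## Route

Step 1
Reactants: 1 1-bromo-4-chlorobutane; 2 triphenylphosphine
Product: 3 (4-chlorobutyl)triphenylphosphonium bromide
Conditions: toluene, 110 °C, 48 h; filtration of the salt
Reagents that add atoms: none
Why: SN2 quaternisation of the phosphine should occur only at the bromide terminus (far better leaving group), which gives the Wittig salt with the C5 chloride intact; no stereocenter is formed.

Step 2
Reactants: 4 (5S)-5-(hydroxymethyl)pyrrolidin-2-one
Product: 5 (2S)-5-oxopyrrolidine-2-carbaldehyde
Conditions: DMP (1.2 equiv), CH2Cl2–MeCN, 0 °C → rt; filtered, concentrated cold, used at once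
Reagents that add atoms: none
Why: Dess–Martin oxidation of the primary alcohol under neutral conditions leaves the lactam alone, and the configurationally labile α-amino aldehyde is not purified so that the chiral-pool centre (future C9a, S) is kept.

Step 3
Reactants: 5 (2S)-5-oxopyrrolidine-2-carbaldehyde; 3 (4-chlorobutyl)triphenylphosphonium bromide
Product: 7 (5S)-5-[(1Z)-5-chloropent-1-en-1-yl]pyrrolidin-2-one, via ylide 6 (not isolated)
Conditions: 3 (1.6 equiv), KN(SiMe3)2 (1.5 equiv), THF, −78 °C, 15 min; then 5, −78 → 0 °C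
Reagents that add atoms: none
Why: Salt-free Wittig olefination with a non-stabilised ylide should give the (Z)-alkene through the kinetically favoured cis-oxaphosphetane (this geometry becomes the cis-epoxide), the lactam N–H being less acidic than the phosphonium salt and the ω-chloride surviving because ylide and aldehyde combine below 0 °C.

Step 4
Reactants: 8 tert-butyl butanoate; 9 (3S)-3-methyloxolane-2,5-dione
Product: 10 (2S)-6-tert-butoxy-5-ethyl-2-methyl-4,6-dioxohexanoic acid
Conditions: 8 (2.2 equiv), LiN(iPr)2 (2.2 equiv), THF, −78 °C; enolate added to 9 (1.0 equiv) in THF, −78 °C; AcOH quench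
Reagents that add atoms: none
Why: Claisen-type C-acylation of the lithium ester enolate by the cyclic anhydride should take place at the less hindered carbonyl (next to CH2, the future C11 ketone), the second equivalent of enolate absorbing the acidic β-keto ester proton and the carboxylate formed next to C13 protecting that chiral-pool centre (S) from enolisation; the new centre between the carbonyls forms as an inconsequential mixture.

Step 5
Reactants: 10 (2S)-6-tert-butoxy-5-ethyl-2-methyl-4,6-dioxohexanoic acid
Product: 11 1-tert-butyl 6-methyl (5S)-2-ethyl-5-methyl-3-oxohexanedioate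
Conditions: Me3SiCHN2 (1.2 equiv), toluene–MeOH (4:1), 0 °C
Reagents that add atoms: (trimethylsilyl)diazomethane, C[Si](C)(C)C=[N+]=[N-]
Why: O-methylation of the carboxylic acid by the diazoalkane (esterification through the diazonium carboxylate pair) is selective because the α-substituted β-keto ester is hardly enolised; no stereocenter is touched.

Step 6
Reactants: 7 (5S)-5-[(1Z)-5-chloropent-1-en-1-yl]pyrrolidin-2-one; 11 1-tert-butyl 6-methyl (5S)-2-ethyl-5-methyl-3-oxohexanedioate
Product: 13 methyl (2S)-5-{[(2S)-2-[(1Z)-5-chloropent-1-en-1-yl]-5-oxopyrrolidin-1-yl]carbonyl}-2-methyl-4-oxoheptanoate, via acylketene 12 (not isolated)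
Conditions: 11 (1.5 equiv), xylenes, 140 °C, slow removal of t-BuOH
Reagents that add atoms: none
Why: Thermolysis of the β-keto tert-butyl ester expels tert-butanol to give the α-ethyl acylketene, which is captured by the lactam N–H (acylketene transfer, the base-free way to acetoacetylate lactams and oxazolidinones), so the N-acyl tether is installed without enolising the ring CH2 or C13.

Step 7
Reactants: 13 methyl (2S)-5-{[(2S)-2-[(1Z)-5-chloropent-1-en-1-yl]-5-oxopyrrolidin-1-yl]carbonyl}-2-methyl-4-oxoheptanoate
Product: 14 methyl (2S)-5-{[(2S)-2-[(2S,3R)-3-(3-chloropropyl)oxiran-2-yl]-5-oxopyrrolidin-1-yl]carbonyl}-2-methyl-4-oxoheptanoate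
Conditions: mCPBA (1.5 equiv), CH2Cl2, 0 °C → rt
Reagents that add atoms: 3-chloroperoxybenzoic acid (mCPBA), OOC(=O)c1cccc(Cl)c1
Why: Prilezhaev epoxidation is stereospecific (Z-alkene to cis-epoxide) and should occur anti to the imide nitrogen, because with the C9a–H bond eclipsing the Z-alkene (allylic 1,3-strain) one face carries the ring CH2 and the other the bulky, non-hydrogen-bonding N-acyl group; this sets C8 (R, with its final oxygen) and C9 (with the oxygen to be displaced), while the non-enolised β-keto imide and the chloride are inert.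

Step 8
Reactants: 14 methyl (2S)-5-{[(2S)-2-[(2S,3R)-3-(3-chloropropyl)oxiran-2-yl]-5-oxopyrrolidin-1-yl]carbonyl}-2-methyl-4-oxoheptanoate
Product: 17 tricyclic keto lactone: (8R,9R,9aS)-hexahydropyrrolo[1,2-a]azepin-3-one with a γ-lactone fused trans across C8–C9 (ring O on C8; carbonyl = tether carbon on C10) and C10 bearing ethyl plus the CO–CH2–(S)-CH(CH3)–CO2CH3 chain, via bicyclic imide alcohol 15 (not isolated), via lactone lactam chloride 16 (not isolated)
Conditions: NaH (1.1 equiv), THF–DMPU (10:1), 0.01 M, 0 → 60 °C; then NaI (0.3 equiv), 65 °C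
Reagents that add atoms: none
Why: Proposed new method: NaH is expected to deprotonate the carbon between the two carbonyls (C10); this carbanion opens the epoxide at C9 by intramolecular SN2 (5-exo-tet, forming the C9–C10 bond and closing the temporary imide ring N4–C(=O)–C10–C9–C9a of 15), the C8 alkoxide set free adds to the twisted imide carbonyl (5-exo-trig addition–elimination) and expels the lactam anion, which opens the temporary ring to γ-lactone 16, and this amide anion closes the azepane by 7-exo-tet displacement of the C5 chloride (iodide-catalysed). The closest known reactions are the acetoacetic ester–epoxide synthesis of α-acyl-γ-butyrolactones (C-alkylation, then acyl transfer to the new alkoxide), carbanion–epoxide ring closures of the epoxynitrile type, alkoxide cleavage of N-acyl lactams and lactam N-alkylation to seven-membered rings; new is their combination through an N-acyl lactam that is tether, acyl donor and masked nitrogen nucleophile at once. C9 is set by inversion at the epoxide carbon and C8 keeps the epoxide configuration, so the 8,9-trans lactone is in place before the seven-membered ring exists (cyclisation onto a preformed azepine would be expected to give the cis fusion); C9a is that of 4, and the quaternary C10 is uncontrolled, which is harmless because step 9 resets it. C- over O-alkylation and C9 over C8 attack should be secured by the exocyclic ketone enolate, which lets C10 reach C9 in the favoured five-membered mode, whereas the enolate oxygen would need a seven-membered and attack at C8 a six-membered endo transition state. Acyl transfer has to outrun ether formation between the alkoxide and the C5 chloride (addition to an activated imide carbonyl through a five-membered ring should be far faster than SN2 at a primary chloride), and the final N-alkylation needs a persistent amide anion, which is assured because C10 is already quaternary and 17 has no more acidic proton.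

Step 9
Reactants: 17 tricyclic keto lactone
Product: 19 spiroketal lactam (8R,9R,9aS,10S,11S,13S): the target skeleton with a C3 lactam carbonyl in place of the C3 side chain, via hydroxy keto ester 18 (not isolated)
Conditions: 1 M aq. H2SO4–1,4-dioxane (1:2), 85 °C; then TsOH·H2O (0.1 equiv), toluene, 4 Å MS, 80 °C
Reagents that add atoms: water, O
Why: Acid hydrolysis cleaves the lactone at its acyl–oxygen bond (C8–O and its configuration are kept), the β-keto acid loses the tether carbon as CO2, and hydroxy ketone 18 ketalises and lactonises onto the C14 ester; because the spiroketal opens and closes reversibly and C10 is enolisable in the open form, C10 and C11 should settle under thermodynamic control with ethyl trans to the C9 substituent and syn to the smaller lactone oxygen instead of CH2, while C13 (not enolised in acid) keeps its configuration.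

Step 10
Reactants: 20 3-methylfuran-2(5H)-one
Product: 21 3-methyl-2-(triisopropylsilyloxy)furan
Conditions: iPr3SiOTf (1.1 equiv), Et3N (1.3 equiv), CH2Cl2, 0 °C
Reagents that add atoms: triisopropylsilyl trifluoromethanesulfonate, CC(C)[Si](OS(=O)(=O)C(F)(F)F)(C(C)C)C(C)C
Why: Soft enolisation and O-silylation of the butenolide gives the aromatic 2-silyloxyfuran, the vinylogous nucleophile for step 11; no stereocenter is formed.

Step 11
Reactants: 19 spiroketal lactam; 21 3-methyl-2-(triisopropylsilyloxy)furan
Product: 23 (3S,8R,9R,9aS,10S,11S,13S,18S)-19,20-didehydro target (4-methyl-5-oxo-2,5-dihydrofuran-2-yl group on C3), via O-silyl hemiaminal 22 (not isolated)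
Conditions: IrCl(CO)(PPh3)2 (1 mol %), (Me2SiH)2O (2.0 equiv), toluene, rt; then 21 (1.5 equiv), 2-nitrobenzoic acid (1.1 equiv), MeCN, 0 °C → rt
Reagents that add atoms: none
Why: Iridium-catalysed hydrosilylation reduces only the tertiary lactam (the lactone of the spiroketal is left) to hemiaminal 22, which ionises to the bicyclic iminium ion and is attacked by C5 of the silyloxyfuran in a vinylogous Mannich reaction; the nucleophile should enter C3 on the face opposite the C9a–C9 bond (3,9a-trans pyrrolidine, C3 S), and C18 (S) should follow from the usual open transition state of silyloxyfuran additions to cyclic iminium ions.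

Step 12
Reactants: 23 19,20-didehydro target
Product: 24 CNP0419197.1 (3S,8R,9R,9aS,10S,11S,13S,18S,20S)
Conditions: H2 (1 atm), Pd/C (10 wt %), EtOAc, rt
Reagents that add atoms: none
Why: Heterogeneous hydrogenation should add H2 to the butenolide alkene from the face opposite the C18 substituent, placing the C20 methyl cis to the pyrrolidine branch (S); the spiroketal lactone, the tertiary amine and the other eight stereocenters are untouched.

## Compound list

1 | 1-bromo-4-chlorobutane | ClCCCCBr | starting material
2 | triphenylphosphine | c1ccc(cc1)P(c1ccccc1)c1ccccc1 | starting material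
3 | (4-chlorobutyl)triphenylphosphonium bromide | [Br-].ClCCCC[P+](c1ccccc1)(c1ccccc1)c1ccccc1 | intermediate
4 | (5S)-5-(hydroxymethyl)pyrrolidin-2-one | OC[C@@H]1CCC(=O)N1 | starting material
5 | (2S)-5-oxopyrrolidine-2-carbaldehyde | O=C[C@@H]1CCC(=O)N1 | intermediate
6 | (4-chlorobutylidene)triphenylphosphorane (ylide) | ClCCCC=P(c1ccccc1)(c1ccccc1)c1ccccc1 | intermediate
7 | (5S)-5-[(1Z)-5-chloropent-1-en-1-yl]pyrrolidin-2-one | ClCCC/C=C\[C@@H]1CCC(=O)N1 | intermediate
8 | tert-butyl butanoate | CCCC(=O)OC(C)(C)C | starting material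
9 | (3S)-3-methyloxolane-2,5-dione ((S)-methylsuccinic anhydride) | C[C@H]1CC(=O)OC1=O | starting material
10 | (2S)-6-tert-butoxy-5-ethyl-2-methyl-4,6-dioxohexanoic acid (C5 epimers) | CCC(C(=O)C[C@H](C)C(O)=O)C(=O)OC(C)(C)C | intermediate
11 | 1-tert-butyl 6-methyl (5S)-2-ethyl-5-methyl-3-oxohexanedioate (C2 epimers) | CCC(C(=O)C[C@H](C)C(=O)OC)C(=O)OC(C)(C)C | intermediate
12 | methyl (2S)-2-methyl-4-oxo-5-(oxomethylidene)heptanoate (acylketene) | CCC(=C=O)C(=O)C[C@H](C)C(=O)OC | intermediate
13 | methyl (2S)-5-{[(2S)-2-[(1Z)-5-chloropent-1-en-1-yl]-5-oxopyrrolidin-1-yl]carbonyl}-2-methyl-4-oxoheptanoate (C5 epimers) | CCC(C(=O)C[C@H](C)C(=O)OC)C(=O)N1C(=O)CC[C@H]1/C=C\CCCCl | intermediate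
14 | methyl (2S)-5-{[(2S)-2-[(2S,3R)-3-(3-chloropropyl)oxiran-2-yl]-5-oxopyrrolidin-1-yl]carbonyl}-2-methyl-4-oxoheptanoate (C5 epimers) | CCC(C(=O)C[C@H](C)C(=O)OC)C(=O)N1C(=O)CC[C@H]1[C@@H]2O[C@@H]2CCCCl | intermediate
15 | methyl (2S)-4-[(1R,7aS)-1-[(1R)-4-chloro-1-hydroxybutyl]-2-ethyl-3,5-dioxohexahydro-1H-pyrrolizin-2-yl]-2-methyl-4-oxobutanoate (C2 epimers; bicyclic imide alcohol) | CCC1(C(=O)C[C@H](C)C(=O)OC)[C@@H]([C@H](O)CCCCl)[C@@H]2CCC(=O)N2C1=O | intermediate
16 | methyl (2S)-4-[(4R,5R)-5-(3-chloropropyl)-3-ethyl-2-oxo-4-[(2S)-5-oxopyrrolidin-2-yl]oxolan-3-yl]-2-methyl-4-oxobutanoate (C3 epimers; lactone lactam chloride) | CCC1(C(=O)C[C@H](C)C(=O)OC)[C@@H]([C@@H](CCCCl)OC1=O)[C@@H]1CCC(=O)N1 | intermediate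
17 | tricyclic keto lactone: (8R,9R,9aS)-pyrrolo[1,2-a]azepin-3-one with trans-fused γ-lactone across C8–C9, C10 bearing ethyl and the 4-methoxy-(3S)-3-methyl-4-oxobutanoyl group (C10 epimers) | CCC1(C(=O)C[C@H](C)C(=O)OC)[C@H]2[C@@H](CCCN3[C@H]2CCC3=O)OC1=O | intermediate
18 | methyl (2S)-5-[(8R,9R,9aS)-8-hydroxy-3-oxooctahydro-1H-pyrrolo[1,2-a]azepin-9-yl]-2-methyl-4-oxoheptanoate (C5 epimers; hydroxy keto ester) | CCC(C(=O)C[C@H](C)C(=O)OC)[C@H]1[C@H](O)CCCN2[C@H]1CCC2=O | intermediate
19 | spiroketal lactam (8R,9R,9aS,10S,11S,13S): target skeleton with C3 lactam carbonyl instead of the C3 side chain | CC[C@H]1[C@H]2[C@@H](CCCN3[C@H]2CCC3=O)O[C@]12C[C@H](C)C(=O)O2 | intermediate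
20 | 3-methylfuran-2(5H)-one | CC1=CCOC1=O | starting material
21 | 3-methyl-2-(triisopropylsilyloxy)furan | Cc1ccoc1O[Si](C(C)C)(C(C)C)C(C)C | intermediate
22 | O-silyl hemiaminal of 19 (C3–O–SiMe2–O–SiMe2H, C3 epimers) | CC[C@H]1[C@H]2[C@@H](CCCN3[C@H]2CCC3O[Si](C)(C)O[SiH](C)C)O[C@]12C[C@H](C)C(=O)O2 | intermediate
23 | (3S,8R,9R,9aS,10S,11S,13S,18S)-19,20-didehydro target (butenolide on C3) | CC[C@H]1[C@H]2[C@@H](CCCN3[C@H]2CC[C@H]3[C@@H]2C=C(C)C(=O)O2)O[C@]12C[C@H](C)C(=O)O2 | intermediate
24 | CNP0419197.1 | CC[C@H]1[C@H]2[C@@H](CCCN3[C@H]2CC[C@H]3[C@@H]2C[C@H](C)C(=O)O2)O[C@]12C[C@H](C)C(=O)O2 | target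

## Step count and risks

Total step count: 12. Longest linear sequence: 8 steps (2, 3, 6, 7, 8, 9, 11, 12 from 4; the branch from 8 and 9 through steps 4–9, 11, 12 is equally long).

The three steps most likely to fail:

1. Step 8 (proposed new method). The opening of the hindered epoxide by the fully substituted carbanion may be slow or unselective, or the alkoxide and amide anion may be consumed by side reactions before the azepane closes. The fallback uses only known reactions, run stepwise, with a cyclic sulfate in place of the epoxide, and sets out from 13. OsO4 (cat.)/NMO syn-dihydroxylation of the Z-alkene on the face remote from the imide nitrogen should give methyl (2S)-5-{[(2S)-2-[(1S,2R)-5-chloro-1,2-dihydroxypentyl]-5-oxopyrrolidin-1-yl]carbonyl}-2-methyl-4-oxoheptanoate F1. SOCl2/Et3N, then RuCl3 (cat.)/NaIO4, converts it into the cyclic sulfate F2. With K2CO3 in MeCN at rt the β-keto imide carbanion opens the far more electrophilic cyclic sulfate at C9 (5-exo-tet, inversion) to the potassium sulfate monoester F3. Dilute H2SO4 in wet THF cleaves the sulfate ester to alcohol 15, Et3N brings about the N→O acyl shift to 16, which is isolated, and NaH/NaI in THF–DMPU closes the azepane. The sequence comes back to the route at 17.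

2. Step 7. The peracid may discriminate poorly between the two alkene faces, or the epoxide may be opened by the imide carbonyl under the acidic conditions. The fallback sets the two C–O centres by osmylation before the tether is attached and sets out from 7. OsO4 (cat.)/NMO dihydroxylation of the N–H lactam, anti to the allylic nitrogen in the same eclipsed conformer, should give (5S)-5-[(1S,2R)-5-chloro-1,2-dihydroxypentyl]pyrrolidin-2-one F4. MeC(OMe)3/PPTS gives the cyclic orthoacetate (5S)-5-[(4S,5R)-5-(3-chloropropyl)-2-methoxy-2-methyl-1,3-dioxolan-4-yl]pyrrolidin-2-one F5. AcBr opens it to (1S,2S)-2-bromo-5-chloro-1-[(2S)-5-oxopyrrolidin-2-yl]pentyl acetate F6 (bromide enters C8 with inversion). K2CO3/MeOH closes (5S)-5-[(2S,3R)-3-(3-chloropropyl)oxiran-2-yl]pyrrolidin-2-one F7 (second inversion at C8, net retention at both carbons). Thermal acylation with 11 as in step 6 then comes back to the route at 14.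

3. Step 6. The α-ethyl acylketene may dimerise or decompose faster than it is captured by the weakly nucleophilic lactam N–H. The fallback builds the tether in two stages on nitrogen and sets out from 7. Butanoyl chloride, Et3N and DMAP give (5S)-1-butanoyl-5-[(1Z)-5-chloropent-1-en-1-yl]pyrrolidin-2-one F8. LiN(SiMe3)2 in THF at −78 °C, then anhydride 9 (Claisen-type C-acylation of the chelated exocyclic imide enolate at the less hindered anhydride carbonyl), gives (2S)-5-{[(2S)-2-[(1Z)-5-chloropent-1-en-1-yl]-5-oxopyrrolidin-1-yl]carbonyl}-2-methyl-4-oxoheptanoic acid F9. Me3SiCHN2 then comes back to the route at 13.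

## Further compounds

F1 | step 8 | methyl (2S)-5-{[(2S)-2-[(1S,2R)-5-chloro-1,2-dihydroxypentyl]-5-oxopyrrolidin-1-yl]carbonyl}-2-methyl-4-oxoheptanoate | CCC(C(=O)C[C@H](C)C(=O)OC)C(=O)N1C(=O)CC[C@H]1[C@H](O)[C@H](O)CCCCl
F2 | step 8 | methyl (2S)-5-{[(2S)-2-[(4S,5R)-5-(3-chloropropyl)-2,2-dioxo-1,3,2-dioxathiolan-4-yl]-5-oxopyrrolidin-1-yl]carbonyl}-2-methyl-4-oxoheptanoate | CCC(C(=O)C[C@H](C)C(=O)OC)C(=O)N1C(=O)CC[C@H]1[C@@H]2OS(=O)(=O)O[C@@H]2CCCCl
F3 | step 8 | potassium (1R)-4-chloro-1-[(1R,7aS)-2-ethyl-2-[(3S)-4-methoxy-3-methyl-4-oxobutanoyl]-3,5-dioxohexahydro-1H-pyrrolizin-1-yl]butyl sulfate | [K+].CCC1(C(=O)C[C@H](C)C(=O)OC)[C@@H]([C@H](OS(=O)(=O)[O-])CCCCl)[C@@H]2CCC(=O)N2C1=O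
F4 | step 7 | (5S)-5-[(1S,2R)-5-chloro-1,2-dihydroxypentyl]pyrrolidin-2-one | O[C@H]([C@H](O)CCCCl)[C@@H]1CCC(=O)N1
F5 | step 7 | (5S)-5-[(4S,5R)-5-(3-chloropropyl)-2-methoxy-2-methyl-1,3-dioxolan-4-yl]pyrrolidin-2-one | COC1(C)O[C@H]([C@H](O1)CCCCl)[C@@H]2CCC(=O)N2
F6 | step 7 | (1S,2S)-2-bromo-5-chloro-1-[(2S)-5-oxopyrrolidin-2-yl]pentyl acetate | CC(=O)O[C@H]([C@@H](Br)CCCCl)[C@@H]1CCC(=O)N1
F7 | step 7 | (5S)-5-[(2S,3R)-3-(3-chloropropyl)oxiran-2-yl]pyrrolidin-2-one | O=C1CC[C@@H]([C@@H]2O[C@@H]2CCCCl)N1
F8 | step 6 | (5S)-1-butanoyl-5-[(1Z)-5-chloropent-1-en-1-yl]pyrrolidin-2-one | CCCC(=O)N1C(=O)CC[C@H]1/C=C\CCCCl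
F9 | step 6 | (2S)-5-{[(2S)-2-[(1Z)-5-chloropent-1-en-1-yl]-5-oxopyrrolidin-1-yl]carbonyl}-2-methyl-4-oxoheptanoic acid | CCC(C(=O)C[C@H](C)C(O)=O)C(=O)N1C(=O)CC[C@H]1/C=C\CCCCl
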